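**Retrosynthetic overview**

- The route rests on ring C: its C2=C3 pair, with ring B on C2 and the C1'' methylene on C3, is treated as an aryl alkyl alkyne, and C4(=O) with O1 on ring A as the formyl carbon and phenol oxygen of a salicylaldehyde.
- Ring C is the only ring built and is closed last, by forming C3–C4 and O1–C2 in one Cp*Rh-catalysed anodic formyl C–H/O–H annulation; rings A and B are bought as benzene rings.
- Ring A partner: a mirror-symmetric 3,5-bis(MOM-oxy)-4-prenylphenol (directed lithiation/prenylation of resorcinol bis-MOM ether, then para C–H borylation/oxidation) is ortho-formylated; symmetry allows only one aldehyde, so the prenyl group must end at C6.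
- Alkyne partner: the C1''–C(sp) bond comes from alkylating the B-ring lithium acetylide with the primary triflate of the (2''S,3''R)-diol acetonide; the diol comes from geraniol by Sharpless epoxidation and Payne rearrangement/hydroxide opening (inversion at C2'').
- Global acid cleavage of four MOM ethers and the acetonide ends the route.

Key step: step 14

Remark: flavone numbering is used (ring C: O1–C4; ring A: C5–C8; ring B primed; side chain C1''–C8''); the (2''S,3''R) configuration is read from the given SMILES, and the geraniol-derived intermediates carry the same two centres as C2 and C3.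

**Route**

Step 1
Reactants: 1 resorcinol
Product: 2 1,3-bis(methoxymethoxy)benzene
Conditions: NaH, MOMCl, DMF, 0 °C to rt
Reagents that add atoms: chloromethyl methyl ether, COCCl
Why: Williamson-type O-alkylation of both phenoxides gives the bis-MOM ether, whose two acetal oxygens are the directing groups for the next step.

Step 2
Reactants: 2 1,3-bis(methoxymethoxy)benzene; 3 prenyl bromide
Product: 5 1,3-bis(methoxymethoxy)-2-(3-methylbut-2-en-1-yl)benzene, via aryllithium 4 (not isolated)
Conditions: n-BuLi, THF, 0 °C to rt; then CuI (10 mol %), prenyl bromide, −78 °C to rt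
Reagents that add atoms: none
Why: Directed ortho-metalation places lithium at C2 between the two cooperating MOM ethers, and copper-catalysed SN2 allylation with prenyl bromide should give the linear prenyl arene.

Step 3
Reactants: 5 1,3-bis(methoxymethoxy)-2-(3-methylbut-2-en-1-yl)benzene
Product: 7 3,5-bis(methoxymethoxy)-4-(3-methylbut-2-en-1-yl)phenol, via arylboronate 6 (not isolated)
Conditions: [Ir(OMe)(cod)]2 (1.5 mol %), 4,4'-di-tert-butyl-2,2'-bipyridine, B2pin2, THF, 80 °C; then aq. NaOH, 30 % H2O2, 0 °C to rt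
Reagents that add atoms: hydrogen peroxide, OO (phenol oxygen of 7); bis(pinacolato)diboron, CC1(C)OB(OC1(C)C)B1OC(C)(C)C(C)(C)O1 (boron of intermediate 6 only)
Why: Sterically governed iridium-catalysed aromatic C–H borylation should touch only C5, the one ring C–H with no ortho substituent, and oxidation of the C–B bond in the same flask gives the phenol para to the prenyl group, the trisubstituted alkene being expected to stay inert.

Step 4
Reactants: 7 3,5-bis(methoxymethoxy)-4-(3-methylbut-2-en-1-yl)phenol
Product: 8 6-hydroxy-2,4-bis(methoxymethoxy)-3-(3-methylbut-2-en-1-yl)benzaldehyde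
Conditions: MgCl2, Et3N, (CH2O)n, MeCN, 75 °C; aq. NH4Cl work-up
Reagents that add atoms: paraformaldehyde (as formaldehyde), C=O
Why: Magnesium-phenoxide-directed ortho-formylation (Casnati–Skattebøl reaction) delivers the formyl group next to the free hydroxyl, and since the two ortho positions of 7 are equivalent by symmetry only this salicylaldehyde can form.

Step 5
Reactants: 9 2,4-dihydroxybenzaldehyde
Product: 10 2,4-bis(methoxymethoxy)benzaldehyde
Conditions: NaH, MOMCl, DMF, 0 °C to rt
Reagents that add atoms: chloromethyl methyl ether, COCCl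
Why: Williamson-type MOM protection of both phenols, with NaH ensuring that the hydrogen-bonded 2-hydroxyl is alkylated as well.

Step 6
Reactants: 10 2,4-bis(methoxymethoxy)benzaldehyde
Product: 11 1-ethynyl-2,4-bis(methoxymethoxy)benzene
Conditions: dimethyl (1-diazo-2-oxopropyl)phosphonate, K2CO3, MeOH, 0 °C to rt
Reagents that add atoms: dimethyl (1-diazo-2-oxopropyl)phosphonate, COP(=O)(OC)C(=[N+]=[N-])C(C)=O
Why: Ohira–Bestmann modification of the Seyferth–Gilbert homologation converts the aryl aldehyde into the terminal alkyne under mildly basic conditions that leave MOM ethers intact.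

Step 7
Reactants: 12 geraniol
Product: 13 [(2R,3R)-3-methyl-3-(4-methylpent-3-en-1-yl)oxiran-2-yl]methanol ((2R,3R)-2,3-epoxygeraniol)
Conditions: Ti(OiPr)4 (5 mol %), D-(−)-diethyl tartrate (7.5 mol %), t-BuOOH, 4 Å MS, CH2Cl2, −20 °C
Reagents that add atoms: tert-butyl hydroperoxide, CC(C)(C)OO
Why: Sharpless asymmetric epoxidation acts only on the allylic-alcohol alkene and leaves C6=C7 alone, and the D-(−)-tartrate–titanium complex delivers oxygen to the face that sets both C2 and C3 as R.

Step 8
Reactants: 13 (2R,3R)-2,3-epoxygeraniol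
Product: 15 (2S,3R)-3,7-dimethyloct-6-ene-1,2,3-triol, via terminal epoxide 14 (not isolated)
Conditions: 0.5 M aq. NaOH, t-BuOH, 75 °C
Reagents that add atoms: water, O
Why: Payne rearrangement followed by hydroxide opening of the terminal epoxide at C1 inverts C2 by intramolecular SN2 (R to S) while the tertiary C3–O bond is never broken (stays R), giving the anti triol; direct hydroxide attack at C2 would lead to the same stereoisomer.

Step 9
Reactants: 15 (2S,3R)-3,7-dimethyloct-6-ene-1,2,3-triol
Product: 16 (2S,3R)-1-[(tert-butyldimethylsilyl)oxy]-3,7-dimethyloct-6-ene-2,3-diol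
Conditions: TBSCl (1.05 equiv), imidazole, CH2Cl2, 0 °C
Reagents that add atoms: tert-butyldimethylsilyl chloride, CC(C)(C)[Si](C)(C)Cl
Why: Silylation is sterically selective for the primary hydroxyl over the secondary and tertiary ones.

Step 10
Reactants: 16 (2S,3R)-1-[(tert-butyldimethylsilyl)oxy]-3,7-dimethyloct-6-ene-2,3-diol
Product: 17 tert-butyl(dimethyl){[(4S,5R)-2,2,5-trimethyl-5-(4-methylpent-3-en-1-yl)-1,3-dioxolan-4-yl]methoxy}silane
Conditions: 2,2-dimethoxypropane, PPTS (10 mol %), acetone, 40 °C
Reagents that add atoms: 2,2-dimethoxypropane, COC(C)(C)OC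
Why: Acid-catalysed transketalisation closes the dioxolane over the only free 1,2-diol without breaking a C–O bond at either stereocentre.

Step 11
Reactants: 17 silyl ether of the acetonide
Product: 18 [(4S,5R)-2,2,5-trimethyl-5-(4-methylpent-3-en-1-yl)-1,3-dioxolan-4-yl]methanol
Conditions: Bu4NF, THF, 0 °C to rt
Reagents that add atoms: none
Why: Fluoride-induced desilylation frees the primary alcohol and leaves the acetonide and the alkene untouched.

Step 12
Reactants: 18 acetonide primary alcohol
Product: 19 [(4S,5R)-2,2,5-trimethyl-5-(4-methylpent-3-en-1-yl)-1,3-dioxolan-4-yl]methyl trifluoromethanesulfonate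
Conditions: Tf2O, 2,6-lutidine, CH2Cl2, −78 °C; cold work-up, used at once
Reagents that add atoms: trifluoromethanesulfonic anhydride, O=S(=O)(OS(=O)(=O)C(F)(F)F)C(F)(F)F
Why: O-sulfonylation with a hindered base gives the primary alkyl triflate, the leaving group needed for substitution at a β-oxygenated carbon.

Step 13
Reactants: 11 1-ethynyl-2,4-bis(methoxymethoxy)benzene; 19 primary triflate
Product: 21 (4S,5R)-4-{3-[2,4-bis(methoxymethoxy)phenyl]prop-2-yn-1-yl}-2,2,5-trimethyl-5-(4-methylpent-3-en-1-yl)-1,3-dioxolane, via lithium acetylide 20 (not isolated)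
Conditions: n-BuLi, THF, −78 °C; then 19, DMPU, −78 to −10 °C
Reagents that add atoms: none
Why: SN2 alkylation of the lithium arylacetylide by the primary triflate forms the C1''–C(sp) bond at a CH2 group, so neither stereocentre is touched.

Step 14
Reactants: 8 6-hydroxy-2,4-bis(methoxymethoxy)-3-(3-methylbut-2-en-1-yl)benzaldehyde; 21 aryl alkyl alkyne
Product: 22 2-[2,4-bis(methoxymethoxy)phenyl]-5,7-bis(methoxymethoxy)-6-(3-methylbut-2-en-1-yl)-3-{[(4S,5R)-2,2,5-trimethyl-5-(4-methylpent-3-en-1-yl)-1,3-dioxolan-4-yl]methyl}-4H-chromen-4-one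
Conditions: [Cp*RhCl2]2 (5 mol %), NaOPiv, t-AmOH/H2O (3:1), graphite-felt anode, Pt cathode, undivided cell, constant current 2 mA, 90 °C, N2
Reagents that add atoms: none
Why: The phenoxide of 8 binds Cp*Rh (trivalent rhodium) and directs pivalate-assisted cleavage of the formyl C–H bond to a five-membered acyl rhodacycle; alkyne 21 inserts into the Rh–acyl bond (C3–C4), and C–O reductive elimination from the seven-membered rhodacycle forms O1–C2, after which monovalent rhodium is reoxidised at the anode while protons are reduced to H2 at the cathode. The closest known reaction type is the Cp*Rh-catalysed oxidative annulation of salicylaldehydes with internal alkynes to 2,3-disubstituted chromones, including its electrochemical variant. Ring C closes in a formal [4+2] mode, four atoms (O1, C8a, C4a, C4) coming from 8 and two from the alkyne, the last bond being made by C–O reductive elimination. No stereocentre is formed, and the acetonide-held C2'' and C3'' lie outside all bond changes. The step needs insertion regiochemistry, which the electron-rich aryl group should secure because aryl alkyl alkynes insert with the aryl-bearing carbon remaining on rhodium, so ring B ends at C2 and the CH2 at C3. The C6 position of the prenyl group is already fixed because only one ortho oxygen of 8 is free, and anodic reoxidation keeps copper or silver oxidants away from the three trisubstituted alkenes and the acetals.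

Step 15
Reactants: 22 tetra-MOM acetonide of the target
Product: 23 2-(2,4-dihydroxyphenyl)-3-[(2S,3R)-2,3-dihydroxy-3,7-dimethyloct-6-en-1-yl]-5,7-dihydroxy-6-(3-methylbut-2-en-1-yl)-4H-chromen-4-one (target)
Conditions: 3 M aq. HCl/MeOH (1:5), rt to 40 °C
Reagents that add atoms: none
Why: Acid-catalysed acetal cleavage removes the four MOM ethers and the isopropylidene ketal at their acetal carbons, so the C–O bonds at C2'' and C3'' and their configuration are retained.

**Compound list**

1 | resorcinol | Oc1cccc(O)c1 | starting material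
2 | 1,3-bis(methoxymethoxy)benzene | COCOc1cccc(OCOC)c1 | intermediate
3 | prenyl bromide (1-bromo-3-methylbut-2-ene) | CC(C)=CCBr | starting material
4 | [2,6-bis(methoxymethoxy)phenyl]lithium | [Li]c1c(OCOC)cccc1OCOC | intermediate (not isolated)
5 | 1,3-bis(methoxymethoxy)-2-(3-methylbut-2-en-1-yl)benzene | COCOc1cccc(OCOC)c1CC=C(C)C | intermediate
6 | 2-[3,5-bis(methoxymethoxy)-4-(3-methylbut-2-en-1-yl)phenyl]-4,4,5,5-tetramethyl-1,3,2-dioxaborolane | COCOc1cc(B2OC(C)(C)C(C)(C)O2)cc(OCOC)c1CC=C(C)C | intermediate (not isolated)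
7 | 3,5-bis(methoxymethoxy)-4-(3-methylbut-2-en-1-yl)phenol | COCOc1cc(O)cc(OCOC)c1CC=C(C)C | intermediate
8 | 6-hydroxy-2,4-bis(methoxymethoxy)-3-(3-methylbut-2-en-1-yl)benzaldehyde | O=Cc1c(O)cc(OCOC)c(CC=C(C)C)c1OCOC | intermediate
9 | 2,4-dihydroxybenzaldehyde | O=Cc1ccc(O)cc1O | starting material
10 | 2,4-bis(methoxymethoxy)benzaldehyde | O=Cc1ccc(OCOC)cc1OCOC | intermediate
11 | 1-ethynyl-2,4-bis(methoxymethoxy)benzene | C#Cc1ccc(OCOC)cc1OCOC | intermediate
12 | geraniol | CC(C)=CCC/C(C)=C/CO | starting material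
13 | [(2R,3R)-3-methyl-3-(4-methylpent-3-en-1-yl)oxiran-2-yl]methanol | CC(C)=CCC[C@@]1(C)O[C@@H]1CO | intermediate
14 | (2R)-6-methyl-2-[(2S)-oxiran-2-yl]hept-5-en-2-ol | CC(C)=CCC[C@@](C)(O)[C@@H]1CO1 | intermediate (not isolated)
15 | (2S,3R)-3,7-dimethyloct-6-ene-1,2,3-triol | CC(C)=CCC[C@@](C)(O)[C@@H](O)CO | intermediate
16 | (2S,3R)-1-[(tert-butyldimethylsilyl)oxy]-3,7-dimethyloct-6-ene-2,3-diol | CC(C)=CCC[C@@](C)(O)[C@@H](O)CO[Si](C)(C)C(C)(C)C | intermediate
17 | tert-butyl(dimethyl){[(4S,5R)-2,2,5-trimethyl-5-(4-methylpent-3-en-1-yl)-1,3-dioxolan-4-yl]methoxy}silane | CC(C)=CCC[C@@]1(C)OC(C)(C)O[C@H]1CO[Si](C)(C)C(C)(C)C | intermediate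
18 | [(4S,5R)-2,2,5-trimethyl-5-(4-methylpent-3-en-1-yl)-1,3-dioxolan-4-yl]methanol | CC(C)=CCC[C@@]1(C)OC(C)(C)O[C@H]1CO | intermediate
19 | [(4S,5R)-2,2,5-trimethyl-5-(4-methylpent-3-en-1-yl)-1,3-dioxolan-4-yl]methyl trifluoromethanesulfonate | CC(C)=CCC[C@@]1(C)OC(C)(C)O[C@H]1COS(=O)(=O)C(F)(F)F | intermediate
20 | {[2,4-bis(methoxymethoxy)phenyl]ethynyl}lithium | [Li]C#Cc1ccc(OCOC)cc1OCOC | intermediate (not isolated)
21 | (4S,5R)-4-{3-[2,4-bis(methoxymethoxy)phenyl]prop-2-yn-1-yl}-2,2,5-trimethyl-5-(4-methylpent-3-en-1-yl)-1,3-dioxolane | CC(C)=CCC[C@@]1(C)OC(C)(C)O[C@H]1CC#Cc1ccc(OCOC)cc1OCOC | intermediate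
22 | 2-[2,4-bis(methoxymethoxy)phenyl]-5,7-bis(methoxymethoxy)-6-(3-methylbut-2-en-1-yl)-3-{[(4S,5R)-2,2,5-trimethyl-5-(4-methylpent-3-en-1-yl)-1,3-dioxolan-4-yl]methyl}-4H-chromen-4-one | CC(C)=CCC[C@@]1(C)OC(C)(C)O[C@H]1Cc1c(-c2ccc(OCOC)cc2OCOC)oc2cc(OCOC)c(CC=C(C)C)c(OCOC)c2c1=O | intermediate
23 | 2-(2,4-dihydroxyphenyl)-3-[(2S,3R)-2,3-dihydroxy-3,7-dimethyloct-6-en-1-yl]-5,7-dihydroxy-6-(3-methylbut-2-en-1-yl)-4H-chromen-4-one | CC(C)=CCC[C@@](C)(O)[C@@H](O)Cc1c(-c2ccc(O)cc2O)oc2cc(O)c(CC=C(C)C)c(O)c2c1=O | target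

**Step count**

Total: 15 steps. Longest linear sequence: 9 steps (steps 7 to 15, geraniol to target).

**Steps most likely to fail**

1. Step 14. The hindered alkyne may insert slowly, the acyl rhodacycle may lose CO, the electron-rich phenoxide may be oxidised directly at the anode, or insertion may occur in the opposite orientation. The fallback builds ring C by classical cyclodehydration of a 1,3-diketone; it sets out from 21 and 8 and returns at 22. Alkyne 21 is hydrated with Ph3PAuNTf2 in wet dioxane, where the electron-rich aryl group should place the carbonyl on the aryl-bearing carbon, giving the aryl ketone F1. Aldehyde 8 is O-allylated (allyl bromide, K2CO3, DMF) to the allyl ether F2. Deprotonation of F1 with LiN(iPr)2 at −78 °C gives the lithium enolate F3, which adds to F2 to give the aldol F4 as a diastereomer mixture of no consequence. Dess–Martin oxidation gives the 1,3-diketone F5. Pd(PPh3)4 with excess morpholine removes the allyl group to give the free phenol F6, which on warming with PPTS in toluene closes onto the B-ring carbonyl and loses water to give 22. The C2'' oxygen stays locked in the acetonide throughout, so it cannot trap the diketone.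

2. Step 15. During the long acid exposure needed for the hindered acetonide, the prenyl group may cyclise onto a neighbouring free phenol, or the tertiary carbinol may add to the C6''=C7'' alkene. The fallback is a staged deprotection from 22 to 23. The acetonide is hydrolysed first in 80 % aqueous acetic acid at 45 °C while all phenols are still capped, giving the tetra-MOM diol F7. The MOM ethers are then cleaved within minutes by ZnBr2 and n-PrSH in CH2Cl2 at 0 °C, a thiol-assisted Lewis-acid cleavage without protic acid, to give 23.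

3. Step 3. Iridium hydride or pinacolborane may hydroborate or isomerise the prenyl alkene, or the electron-rich phenol may be over-oxidised. The fallback installs the oxygen before the alkene is present; it sets out from 2 and returns at 7. Borylation of 2 under the same iridium conditions gives the 5-boronate F8, which is oxidised (H2O2, NaOH) to 3,5-bis(methoxymethoxy)phenol F9. Silylation (iPr3SiCl, imidazole) gives the silyl ether F10. n-BuLi lithiates between the two MOM ethers, since the bulky silyl ether does not direct, giving the aryllithium F11. Copper-catalysed reaction with prenyl bromide 3 gives F12, and Bu4NF then frees phenol 7.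

**Further compounds**

F1 | step 14 | 1-[2,4-bis(methoxymethoxy)phenyl]-3-[(4S,5R)-2,2,5-trimethyl-5-(4-methylpent-3-en-1-yl)-1,3-dioxolan-4-yl]propan-1-one | CC(C)=CCC[C@@]1(C)OC(C)(C)O[C@H]1CCC(=O)c1ccc(OCOC)cc1OCOC
F2 | step 14 | 6-(allyloxy)-2,4-bis(methoxymethoxy)-3-(3-methylbut-2-en-1-yl)benzaldehyde | O=Cc1c(OCC=C)cc(OCOC)c(CC=C(C)C)c1OCOC
F3 | step 14 | lithium enolate of F1 | CC(C)=CCC[C@@]1(C)OC(C)(C)O[C@H]1CC=C(O[Li])c1ccc(OCOC)cc1OCOC
F4 | step 14 | aldol adduct of F1 and F2 (diastereomer mixture at the two new carbons) | CC(C)=CCC[C@@]1(C)OC(C)(C)O[C@H]1CC(C(=O)c1ccc(OCOC)cc1OCOC)C(O)c1c(OCC=C)cc(OCOC)c(CC=C(C)C)c1OCOC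
F5 | step 14 | 1-[6-(allyloxy)-2,4-bis(methoxymethoxy)-3-(3-methylbut-2-en-1-yl)phenyl]-3-[2,4-bis(methoxymethoxy)phenyl]-2-{[(4S,5R)-2,2,5-trimethyl-5-(4-methylpent-3-en-1-yl)-1,3-dioxolan-4-yl]methyl}propane-1,3-dione | CC(C)=CCC[C@@]1(C)OC(C)(C)O[C@H]1CC(C(=O)c1ccc(OCOC)cc1OCOC)C(=O)c1c(OCC=C)cc(OCOC)c(CC=C(C)C)c1OCOC
F6 | step 14 | free-phenol 1,3-diketone from F5 | CC(C)=CCC[C@@]1(C)OC(C)(C)O[C@H]1CC(C(=O)c1ccc(OCOC)cc1OCOC)C(=O)c1c(O)cc(OCOC)c(CC=C(C)C)c1OCOC
F7 | step 15 | 2-[2,4-bis(methoxymethoxy)phenyl]-3-[(2S,3R)-2,3-dihydroxy-3,7-dimethyloct-6-en-1-yl]-5,7-bis(methoxymethoxy)-6-(3-methylbut-2-en-1-yl)-4H-chromen-4-one | CC(C)=CCC[C@@](C)(O)[C@@H](O)Cc1c(-c2ccc(OCOC)cc2OCOC)oc2cc(OCOC)c(CC=C(C)C)c(OCOC)c2c1=O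
F8 | step 3 | 2-[3,5-bis(methoxymethoxy)phenyl]-4,4,5,5-tetramethyl-1,3,2-dioxaborolane | COCOc1cc(OCOC)cc(B2OC(C)(C)C(C)(C)O2)c1
F9 | step 3 | 3,5-bis(methoxymethoxy)phenol | COCOc1cc(O)cc(OCOC)c1
F10 | step 3 | [3,5-bis(methoxymethoxy)phenoxy]tri(propan-2-yl)silane | COCOc1cc(O[Si](C(C)C)(C(C)C)C(C)C)cc(OCOC)c1
F11 | step 3 | {2,6-bis(methoxymethoxy)-4-[tri(propan-2-yl)silyloxy]phenyl}lithium | [Li]c1c(OCOC)cc(O[Si](C(C)C)(C(C)C)C(C)C)cc1OCOC
F12 | step 3 | [3,5-bis(methoxymethoxy)-4-(3-methylbut-2-en-1-yl)phenoxy]tri(propan-2-yl)silane | COCOc1cc(O[Si](C(C)C)(C(C)C)C(C)C)cc(OCOC)c1CC=C(C)C
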